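Atoms are numbered along the target SMILES (C1 = exocyclic CH2 … C17 = ring-fusion CH; ring A = C2–C6/C17, B = C6–C9/C17, C = the eleven-membered ring). Ring C is disconnected at C3–C16: the γ,δ-unsaturated ketone array C15(=O)–C16–C3–C2=C1 is the retron of a Carroll rearrangement. A 13-membered β-keto lactone, in which the C1 allylic oxygen on ring A is acylated by the C16 acetoacetyl terminus of the C9 side chain, contracts by [3,3] shift and loss of CO2 to the 11-membered carbocycle, forming C3–C16, the C3 stereocentre and the exocyclic methylene in one operation. The hydrindene stereocentres are relayed from one purchased silyloxycyclopentenone.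

Key step: step 20

Remark: the atom labels C1–C17 defined above are used for every intermediate; vinylketene dimethyl acetal 2 is assumed to be available as a stock reagent.

Step 1
Reactants: 1 (S)-4-(tert-butyldimethylsilyloxy)cyclopent-2-en-1-one; 2 1,1-dimethoxybuta-1,3-diene
Product: 4 cis-fused dienone ketal (C7 ketone; C8=C9; C3=C4; C5 dimethyl ketal), via Diels–Alder adduct 3 (not isolated)
Conditions: 2 (2 equiv), toluene, 80 °C; then DBU, 0 °C
Reagents that add atoms: none
Why: Normal-demand Diels–Alder reaction of the electron-rich vinylketene acetal (acetal carbon to the α-carbon C6, CH2 terminus to the β-carbon C17) should occur anti to the C9 silyloxy group and is necessarily cis-fused, so the purchased centre sets C6 and C17 before E1cB β-elimination erases it and unveils the C8=C9 enone.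

Step 2
Reactants: 4 cis-fused dienone ketal
Product: 5 C6-methyl dienone ketal (6-CH3 cis to H17)
Conditions: LDA, THF, −78 °C; MeI, DMPU, −78 → −40 °C
Reagents that add atoms: iodomethane, CI
Why: Kinetic α′-enolate alkylation: LDA removes the only α′-proton (C6–H) and iodomethane should enter on the convex face anti to the C17–C2 bond, which keeps the hydrindane cis-fused and makes C6 quaternary.

Step 3
Reactants: 5 C6-methyl dienone ketal
Product: 7 β-hydroxy enone (7-OH cis to C5; C5 ketone conjugated to C3=C4), via ketal alcohol 6 (not isolated)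
Conditions: NaBH4, CeCl3·7H2O, MeOH, −78 °C; then 1 M HCl, THF, 0 °C
Reagents that add atoms: water, O
Why: Luche 1,2-reduction should deliver hydride to C7 from the face of the C6 methyl group (anti to the bulky C5 ketal), placing 7-OH cis to C5, and dilute acid then hydrolyses the allylic ketal to the C5 enone.

Step 4
Reactants: 7 β-hydroxy enone
Product: 8 hydroxy acetate (C7 acetate; 5-OH cis to 6-CH3; 5,7-anti)
Conditions: CH3CHO (6 equiv), SmI2 (0.3 equiv), THF, −10 °C
Reagents that add atoms: acetaldehyde, CC=O
Why: Evans–Tishchenko reduction: the C7 hemiacetal formed with acetaldehyde transfers hydride to the C5 carbonyl through a Sm-chelated six-membered transition state, which should give the 5,7-anti product (5-OH cis to the C6 methyl) and leaves C7–O as the acetate needed in step 8.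

Step 5
Reactants: 8 hydroxy acetate
Product: 9 C5 propionate C7 acetate
Conditions: (EtCO)2O, DMAP, Et3N, CH2Cl2, rt
Reagents that add atoms: propionic anhydride, CCC(=O)OC(=O)CC
Why: DMAP-catalysed acylation of the hindered secondary alcohol installs the C5 propionate of the target.

Step 6
Reactants: 9 C5 propionate C7 acetate
Product: 10 C2 enone (C2 ketone conjugated to C3=C4)
Conditions: Rh2(cap)4 (1 mol%), t-BuOOH, NaHCO3, CH2Cl2, rt
Reagents that add atoms: tert-butyl hydroperoxide, CC(C)(C)OO
Why: Rh-catalysed allylic C–H oxidation should convert the only unactivated allylic methylene (C2; C5–H and C7–H are deactivated by acyloxy groups and C17–H is tertiary) into the C2 ketone.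

Step 7
Reactants: 10 C2 enone
Product: 11 C2 enol triflate (C2=C3)
Conditions: L-Selectride, THF, −78 °C; then PhNTf2, −78 → 0 °C
Reagents that add atoms: N-phenyl-bis(trifluoromethanesulfonimide), O=S(=O)(N(c1ccccc1)S(=O)(=O)C(F)(F)F)C(F)(F)F
Why: Conjugate hydride reduction of the β-unsubstituted cyclohexenone gives the C2–C3 enolate regiospecifically, and O-triflation fixes the C2=C3 double bond.

Step 8
Reactants: 11 C2 enol triflate
Product: 14 carboxylic acid (C9 CH2CO2H cis to C2; C7=C8), via bis(silyl ketene acetal) 12 (not isolated), via silyl ester 13 (not isolated)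
Conditions: LDA (3 equiv), TMSCl, Et3N, THF, −78 → 50 °C; then 1 M HCl
Reagents that add atoms: none
Why: Ireland–Claisen rearrangement: the silyl ketene acetal of the allylic C7 acetate should transfer C10 suprafacially to C9 through a boat transition state, so the side chain arrives on the concave face cis to C2, while the C5 propionate (homoallylic oxygen) is silylated only reversibly.

Step 9
Reactants: 14 carboxylic acid
Product: 15 S-ethyl thioester
Conditions: EtSH, DCC, DMAP (cat.), CH2Cl2, 0 °C → rt
Reagents that add atoms: ethanethiol, CCS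
Why: Steglich-type thioesterification makes the side-chain α-protons about four pKa units more acidic than those of the C5 propionate.

Step 10
Reactants: 15 S-ethyl thioester
Product: 16 (10S)-methyl thioester
Conditions: LiHMDS (1.05 equiv), THF/DMPU, −78 °C; MeI
Reagents that add atoms: iodomethane, CI
Why: Chemoselective thioester enolate alkylation: with H9 eclipsing the enolate (A1,3 strain) iodomethane should attack anti to C17, whose C2 enol triflate lies on the same face as the side chain, which gives (10S).

Step 11
Reactants: 16 (10S)-methyl thioester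
Product: 17 C7–C8 saturated thioester
Conditions: 2-nitrobenzenesulfonylhydrazide, Et3N, CH2Cl2, rt
Reagents that add atoms: none
Why: Diimide reduction is sensitive to substitution and should saturate the cis-disubstituted C7=C8 bond while leaving the trisubstituted enol triflate and the thioester untouched.

Step 12
Reactants: 17 C7–C8 saturated thioester
Product: 18 (10S) aldehyde (C11 = CHO)
Conditions: DIBAL-H (1.1 equiv), toluene, −78 °C
Reagents that add atoms: none
Why: Partial DIBAL-H reduction of the thioester stops at the aldehyde at −78 °C, the hindered C5 propionate reacting far more slowly.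

Step 13
Reactants: 18 (10S) aldehyde
Product: 19 (11S) homoallylic alcohol (10,11-syn)
Conditions: (R,R)-diisopropyl tartrate allylboronate, 4 Å MS, toluene, −78 °C
Reagents that add atoms: (4R,5R)-diisopropyl 2-allyl-1,3,2-dioxaborolane-4,5-dicarboxylate, C=CCB1O[C@@H](C(=O)OC(C)C)[C@H](C(=O)OC(C)C)O1
Why: Tartrate-controlled allylboration through a chair transition state adds to the Si face, which is also the Felkin–Anh face of the α-methyl aldehyde (matched pair), and should give the 10,11-syn (11S) alcohol.

Step 14
Reactants: 19 (11S) homoallylic alcohol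
Product: 20 C11 acetate
Conditions: Ac2O, pyridine, DMAP (cat.), CH2Cl2, 0 °C → rt
Reagents that add atoms: acetic anhydride, CC(=O)OC(C)=O
Why: Standard O-acetylation installs the C11 acetate of the target.

Step 15
Reactants: 20 C11 acetate
Product: 21 (E)-enal (C13=C14 bearing the C14 methyl; C15 = CHO)
Conditions: methacrolein (10 equiv), Hoveyda–Grubbs II (5 mol%), CH2Cl2, 40 °C
Reagents that add atoms: methacrolein, C=C(C)C=O
Why: Olefin cross-metathesis of the terminal olefin with the 1,1-disubstituted enal should give the (E)-trisubstituted enal and leaves the electron-poor enol triflate untouched.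

Step 16
Reactants: 21 (E)-enal
Product: 22 β-hydroxy tert-butyl ester (C15 epimers)
Conditions: t-BuOAc, LDA, THF, −78 °C
Reagents that add atoms: tert-butyl acetate, CC(=O)OC(C)(C)C
Why: Aldol addition of the lithium ester enolate to the enal occurs 1,2 at −78 °C (the esters are inert at this temperature) and forms the C15–C16 bond; the C15 configuration is irrelevant.

Step 17
Reactants: 22 β-hydroxy tert-butyl ester
Product: 23 β-keto tert-butyl ester (C15 ketone)
Conditions: Dess–Martin periodinane, NaHCO3, CH2Cl2, rt
Reagents that add atoms: none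
Why: Dess–Martin oxidation of the only free hydroxyl gives the enone β-keto ester.

Step 18
Reactants: 23 β-keto tert-butyl ester
Product: 24 seco allylic alcohol (C1 CH2OH on C2=C3)
Conditions: Bu3SnCH2OH, Pd(PPh3)4 (10 mol%), LiCl, THF, 65 °C
Reagents that add atoms: (tributylstannyl)methanol, OC[Sn](CCCC)(CCCC)CCCC
Why: Stille coupling of the enol triflate with the hydroxymethylstannane installs C1 as a free allylic alcohol at the last moment, so it needs no protecting group.

Step 19
Reactants: 24 seco allylic alcohol
Product: 26 13-membered β-keto lactone, via acylketene 25 (not isolated)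
Conditions: toluene (1 mM), 110 °C
Reagents that add atoms: none
Why: Acylketene macrolactonisation: thermolysis of the tert-butyl β-keto ester expels tert-butanol, and the acylketene should be trapped intramolecularly by the primary allylic alcohol under high dilution.

Step 20
Reactants: 26 13-membered β-keto lactone
Product: 28 tricyclic enone (11-membered ring C; C15 ketone; exocyclic C2=C1), via β-keto acid 27 (not isolated)
Conditions: 1,2-dichlorobenzene (1 mM), 180 °C, sealed tube
Reagents that add atoms: none
Why: Carroll rearrangement: the ester enol of the β-keto lactone (C16=C(OH)–O–C1–C2=C3) should undergo a concerted [3,3]-sigmatropic shift that forms C16–C3, cleaves O–C1 and turns C2=C3 into the exocyclic C2=C1 olefin, and the β-keto acid 27 then loses CO2, so the ester carbon and oxygen are extruded and the 13-membered lactone becomes the 11-membered carbocycle. The closest known reaction types are the thermal Carroll rearrangement of allyl β-keto esters and the ester-enolate Claisen ring contraction of macrolactones. Ring C is closed by a transannular suprafacial [3,3] closure (a six-atom pericyclic array bridged by the C15–C9–C17 tether), not by an end-to-end cyclisation. The new stereocentre C3 is controlled by the tether: C10 leaves C9 on the concave face above ring A, so bonding on that face of C3 would force the (E)-C13=C14 olefin and sp2 C15 into a seven-atom loop, and C16 should reach C3 only on the face anti to the C17–C9 bond, which is the C3 configuration of the target. The step needs [3,3] bonding at C3 (not [1,3] bonding at C1) and survival of the lactone at 180 °C: the concerted pathway secures the former, and high dilution returns any acylketene formed by retro-addition to the lactone.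

Step 21
Reactants: 28 tricyclic enone
Product: 29 (15R) allylic alcohol
Conditions: (S)-Me-CBS (0.2 equiv), catecholborane, toluene, −78 °C
Reagents that add atoms: none
Why: CBS reduction treats the alkenyl group as the large substituent and should give the (15R) alcohol under catalyst control, and catecholborane does not hydroborate the exocyclic olefin at −78 °C.

Step 22
Reactants: 29 (15R) allylic alcohol
Product: 30 CNP0415604.1 (target)
Conditions: ent-Shi ketone (0.3 equiv), Oxone, K2CO3, Bu4NHSO4, MeCN/DMM/aq. buffer (pH 10.5), 0 °C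
Reagents that add atoms: Oxone (potassium peroxymonosulfate), [K+].[O-]S(=O)(=O)OO
Why: Shi epoxidation: the chiral dioxirane should epoxidise the electron-rich (E)-trisubstituted olefin through a spiro transition state on the face that gives (13S,14S), while the 1,1-disubstituted exocyclic olefin is a poor substrate.

Compound list
1 | (S)-4-(tert-butyldimethylsilyloxy)cyclopent-2-en-1-one | O=C1C=C[C@@H](O[Si](C)(C)C(C)(C)C)C1 | starting material
2 | 1,1-dimethoxybuta-1,3-diene (vinylketene dimethyl acetal) | COC(OC)=CC=C | starting material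
3 | Diels–Alder adduct (cis-fused; C7 ketone; C9 OTBS anti to C2; C5 dimethyl ketal; C3=C4) | C1C=CC(OC)(OC)[C@H]3C(=O)C[C@H](O[Si](C)(C)C(C)(C)C)[C@@H]13 | intermediate (not isolated)
4 | cis-fused dienone ketal (C7 ketone; C8=C9; C3=C4; C5 dimethyl ketal; H6 cis to H17) | C1C=CC(OC)(OC)[C@H]3C(=O)C=C[C@@H]13 | intermediate
5 | C6-methyl dienone ketal (6-CH3 cis to H17; C6 and C17 as in the target) | C1C=CC(OC)(OC)[C@@]3(C)C(=O)C=C[C@@H]13 | intermediate
6 | ketal alcohol (7-OH cis to C5; C5 dimethyl ketal) | C1C=CC(OC)(OC)[C@@]3(C)[C@@H](O)C=C[C@@H]13 | intermediate (not isolated)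
7 | β-hydroxy enone (7-OH cis to C5; C5 ketone; C3=C4; C8=C9) | C1C=CC(=O)[C@@]3(C)[C@@H](O)C=C[C@@H]13 | intermediate
8 | hydroxy acetate (C7 acetate; 5-OH cis to 6-CH3; 5,7-anti; C5 as in the target) | C1C=C[C@H](O)[C@@]3(C)[C@@H](OC(C)=O)C=C[C@@H]13 | intermediate
9 | C5 propionate C7 acetate (C3=C4; C8=C9) | C1C=C[C@H](OC(=O)CC)[C@@]3(C)[C@@H](OC(C)=O)C=C[C@@H]13 | intermediate
10 | C2 enone (C2 ketone conjugated to C3=C4; C5 propionate; C7 acetate; C8=C9) | O=C1C=C[C@H](OC(=O)CC)[C@@]3(C)[C@@H](OC(C)=O)C=C[C@@H]13 | intermediate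
11 | C2 enol triflate (C2=C3; C5 propionate; C7 acetate; C8=C9) | FC(F)(F)S(=O)(=O)OC1=CC[C@H](OC(=O)CC)[C@@]3(C)[C@@H](OC(C)=O)C=C[C@@H]13 | intermediate
12 | bis(trimethylsilyl ketene acetal) of 11 | FC(F)(F)S(=O)(=O)OC1=CC[C@H](OC(=CC)O[Si](C)(C)C)[C@@]3(C)[C@@H](OC(=C)O[Si](C)(C)C)C=C[C@@H]13 | intermediate (not isolated)
13 | rearranged trimethylsilyl ester (C9 CH2CO2SiMe3 cis to C2; C7=C8; C5 ester still as ketene acetal) | FC(F)(F)S(=O)(=O)OC1=CC[C@H](OC(=CC)O[Si](C)(C)C)[C@@]3(C)C=C[C@@H](CC(=O)O[Si](C)(C)C)[C@@H]13 | intermediate (not isolated)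
14 | carboxylic acid (C9 CH2CO2H cis to C2; C9 as in the target; C7=C8) | FC(F)(F)S(=O)(=O)OC1=CC[C@H](OC(=O)CC)[C@@]3(C)C=C[C@@H](CC(=O)O)[C@@H]13 | intermediate
15 | S-ethyl thioester of 14 | FC(F)(F)S(=O)(=O)OC1=CC[C@H](OC(=O)CC)[C@@]3(C)C=C[C@@H](CC(=O)SCC)[C@@H]13 | intermediate
16 | (10S)-methyl S-ethyl thioester | FC(F)(F)S(=O)(=O)OC1=CC[C@H](OC(=O)CC)[C@@]3(C)C=C[C@@H]([C@H](C)C(=O)SCC)[C@@H]13 | intermediate
17 | C7–C8 saturated (10S) thioester | FC(F)(F)S(=O)(=O)OC1=CC[C@H](OC(=O)CC)[C@@]3(C)CC[C@@H]([C@H](C)C(=O)SCC)[C@@H]13 | intermediate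
18 | (10S) aldehyde (C11 = CHO) | FC(F)(F)S(=O)(=O)OC1=CC[C@H](OC(=O)CC)[C@@]3(C)CC[C@@H]([C@H](C)C=O)[C@@H]13 | intermediate
19 | (10S,11S) homoallylic alcohol | FC(F)(F)S(=O)(=O)OC1=CC[C@H](OC(=O)CC)[C@@]3(C)CC[C@@H]([C@H](C)[C@@H](O)CC=C)[C@@H]13 | intermediate
20 | C11 acetate (terminal olefin at C13) | FC(F)(F)S(=O)(=O)OC1=CC[C@H](OC(=O)CC)[C@@]3(C)CC[C@@H]([C@H](C)[C@@H](OC(C)=O)CC=C)[C@@H]13 | intermediate
21 | (E)-enal (C13=C14; 14-CH3; C15 = CHO) | FC(F)(F)S(=O)(=O)OC1=CC[C@H](OC(=O)CC)[C@@]3(C)CC[C@@H]([C@H](C)[C@@H](OC(C)=O)C/C=C(\C)C=O)[C@@H]13 | intermediate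
22 | β-hydroxy tert-butyl ester (C15 carbinol as epimer mixture) | FC(F)(F)S(=O)(=O)OC1=CC[C@H](OC(=O)CC)[C@@]3(C)CC[C@@H]([C@H](C)[C@@H](OC(C)=O)C/C=C(\C)C(O)CC(=O)OC(C)(C)C)[C@@H]13 | intermediate
23 | β-keto tert-butyl ester (C15 ketone) | FC(F)(F)S(=O)(=O)OC1=CC[C@H](OC(=O)CC)[C@@]3(C)CC[C@@H]([C@H](C)[C@@H](OC(C)=O)C/C=C(\C)C(=O)CC(=O)OC(C)(C)C)[C@@H]13 | intermediate
24 | seco allylic alcohol (C1 CH2OH on C2=C3; β-keto tert-butyl ester) | OCC1=CC[C@H](OC(=O)CC)[C@@]3(C)CC[C@@H]([C@H](C)[C@@H](OC(C)=O)C/C=C(\C)C(=O)CC(=O)OC(C)(C)C)[C@@H]13 | intermediate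
25 | acylketene of 24 (C16=C=O) | OCC1=CC[C@H](OC(=O)CC)[C@@]3(C)CC[C@@H]([C@H](C)[C@@H](OC(C)=O)C/C=C(\C)C(=O)C=C=O)[C@@H]13 | intermediate (not isolated)
26 | 13-membered β-keto lactone (C1–O ester of the C16 carboxyl; C2=C3; (E)-C13=C14) | O=C4OCC1=CC[C@H](OC(=O)CC)[C@@]3(C)CC[C@@H]([C@H](C)[C@@H](OC(C)=O)C/C=C(\C)C(=O)C4)[C@@H]13 | intermediate
27 | ring-contracted β-keto acid (C3–C16 bond; 16-CO2H; exocyclic C2=C1) | C=C1[C@H]2C[C@H](OC(=O)CC)[C@@]3(C)CC[C@@H]([C@H](C)[C@@H](OC(C)=O)C/C=C(\C)C(=O)C2C(O)=O)[C@@H]13 | intermediate (not isolated)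
28 | tricyclic enone (11-membered ring; C3 as in the target; C15 ketone; (E)-C13=C14) | C=C1[C@H]2C[C@H](OC(=O)CC)[C@@]3(C)CC[C@@H]([C@H](C)[C@@H](OC(C)=O)C/C=C(\C)C(=O)C2)[C@@H]13 | intermediate
29 | (15R) allylic alcohol | C=C1[C@H]2C[C@H](OC(=O)CC)[C@@]3(C)CC[C@@H]([C@H](C)[C@@H](OC(C)=O)C/C=C(\C)[C@H](O)C2)[C@@H]13 | intermediate
30 | CNP0415604.1 | C=C1[C@H]2C[C@H](OC(=O)CC)[C@@]3(C)CC[C@@H]([C@H](C)[C@@H](OC(C)=O)C[C@@H]4O[C@@]4(C)[C@H](O)C2)[C@@H]13 | target

Total step count: 22. Longest linear sequence: 22 steps (from 1).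

Steps most likely to fail

Step 20 (key step). At the temperature the [3,3] shift needs, retro-addition of the lactone to the acylketene followed by intermolecular recapture (oligomerisation) may outrun the rearrangement, or C16 may approach the wrong face of C3. The fallback replaces the pericyclic contraction by a metal-catalysed ionisation–recombination. Setting out from lactone 26, [Cp*Ru(MeCN)3]PF6 with 2,2′-bipyridine (CH2Cl2, rt) should ionise the allylic C1–O bond; the tethered β-keto carboxylate loses CO2 and the enolate recombines with the π-allyl unit at its more substituted terminus C3 (branched-selective decarboxylative allylation). This returns to the route at enone 28 without a new isolated compound (F0).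

Step 10. Facial discrimination in the enolate alkylation may be incomplete (C10 epimer), and the C5 propionate may be enolised and methylated in competition. The fallback replaces substrate control by auxiliary control. Setting out from acid 14, the mixed pivalic anhydride (PivCl, Et3N) is treated with lithiated (S)-4-benzyloxazolidin-2-one to give the N-acyl oxazolidinone F1. NaHMDS and MeI (THF, −78 °C) should methylate the chelated Z-enolate anti to the benzyl group to give the (10S)-methyl imide F2. LiSEt (EtSH, n-BuLi, THF, 0 °C) then cleaves the auxiliary and returns to the route at thioester 16.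

Step 22. Facial selectivity may be poor if the catalyst-preferred face is not the exposed face of the macrocyclic olefin, or if hydroxyl-directed delivery overrides catalyst control. The fallback sets the epoxide by hydroxyl direction and inverts C15 afterwards. Setting out from enone 28, (R)-Me-CBS and catecholborane should give the (15S) allylic alcohol F3. VO(acac)2 and t-BuOOH should then give the erythro epoxy alcohol F4 ((13S,14S,15S); vanadate-bound hydroxyl, A1,2 strain from the C14 methyl). Mitsunobu inversion (4-nitrobenzoic acid, PPh3, DIAD) gives the (15R) 4-nitrobenzoate F5, and brief K2CO3/MeOH at 0 °C removes the activated ester to return to the route at target 30.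

Further compounds
F0 | step 20 | none | none
F1 | step 10 | N-acyl (S)-4-benzyloxazolidin-2-one of acid 14 | FC(F)(F)S(=O)(=O)OC1=CC[C@H](OC(=O)CC)[C@@]3(C)C=C[C@@H](CC(=O)N4[C@@H](Cc5ccccc5)COC4=O)[C@@H]13
F2 | step 10 | (10S)-methyl N-acyl oxazolidinone | FC(F)(F)S(=O)(=O)OC1=CC[C@H](OC(=O)CC)[C@@]3(C)C=C[C@@H]([C@H](C)C(=O)N4[C@@H](Cc5ccccc5)COC4=O)[C@@H]13
F3 | step 22 | (15S) allylic alcohol (C15 epimer of 29) | C=C1[C@H]2C[C@H](OC(=O)CC)[C@@]3(C)CC[C@@H]([C@H](C)[C@@H](OC(C)=O)C/C=C(\C)[C@@H](O)C2)[C@@H]13
F4 | step 22 | (13S,14S,15S) erythro epoxy alcohol (C15 epimer of the target) | C=C1[C@H]2C[C@H](OC(=O)CC)[C@@]3(C)CC[C@@H]([C@H](C)[C@@H](OC(C)=O)C[C@@H]4O[C@@]4(C)[C@@H](O)C2)[C@@H]13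
F5 | step 22 | (15R) 4-nitrobenzoate of the target | C=C1[C@H]2C[C@H](OC(=O)CC)[C@@]3(C)CC[C@@H]([C@H](C)[C@@H](OC(C)=O)C[C@@H]4O[C@@]4(C)[C@H](OC(=O)c5ccc(cc5)[N+](=O)[O-])C2)[C@@H]13
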